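**Plan**

1. Retrosynthesis: the six benzyl ethers go first; then the interflavan bond C4(upper)–C8(lower) is cut to a 4-alkoxy-epiguibourtinidol (cation precursor 21) and protected epicatechin 11; then in each flavan the pyran ring is cut at O1–C8a and C2–C3, back to an aryl aldehyde (ring B or E, carrying C2=O1) and a 2-(2-bromoaryl)ethane-1,1-diboronate (ring A or D, carrying C4 and C3).
2. Enabling feature: in pyran ring F of the lower unit (and ring C of the upper) O1 on C2 and the hydroxyl on C3 are a cis-1,2-dioxygen pair, and C8a lies ortho to the benzylic C4 on ring D. C3–C4–C4a–C8a is therefore a latent 1,4-dipole (boron-stabilised C3 nucleophile, C8a–Br electrophile) across which the aldehyde C2=O1 adds in a formal [4+2] sense. Boron makes C3 nucleophilic, stands in for the 3-OH so that only O1 can reach C8a, and is oxidised to OH with retention.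
3. Forward order: lithiated diborylmethane 6 is made once (step 4) and serves both fragments; ring D fragment 7 (steps 1–3 and 5); a one-flask copper addition/palladium etherification/oxidation closes ring F and gives protected epicatechin 11 (step 6); ring A fragment 16 (steps 7–10) undergoes the same operation to close ring C (step 11); DDQ activates C4 (step 12); Lewis-acid coupling joins C4 to C8 (step 13); hydrogenolysis (step 14).
4. Stereochemistry: C2 and C3 of both units (2R,3R, cis) come from the chiral copper–phosphoramidite catalyst (syn addition to the aldehyde Si face) and stereoretentive C–B oxidation; C4 (4R, 4β) comes from substrate control, the nucleophile entering anti to the 2-aryl and 3-hydroxyl groups.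

Key step: step 6

Remark: the target is read as epiguibourtinidol-(4β→8)-epicatechin with all five stereocentres R; compounds 1, 5, 8, 12 and 17 are taken as catalogue chemicals.

**Route**

Step 1
Reactants: 1 1,3-bis(benzyloxy)-5-bromobenzene
Product: 2 2,4-bis(benzyloxy)-6-bromobenzaldehyde
Conditions: POCl3, DMF, 0 → 75 °C; then H2O
Reagents that add atoms: N,N-dimethylformamide CN(C)C=O; water O
Why: Vilsmeier–Haack formylation of the doubly activated arene should go para to one benzyloxy group and ortho to the other, at the site flanked by bromine and one ether in preference to the site between the two ether groups.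

Step 2
Reactants: 2 2,4-bis(benzyloxy)-6-bromobenzaldehyde
Product: 3 [2,4-bis(benzyloxy)-6-bromophenyl]methanol
Conditions: NaBH4, THF/MeOH, 0 °C
Reagents that add atoms: none
Why: Borohydride reduction of an aryl aldehyde; the aryl bromide and the benzyl ethers are inert.

Step 3
Reactants: 3 [2,4-bis(benzyloxy)-6-bromophenyl]methanol
Product: 4 1,5-bis(benzyloxy)-3-bromo-2-(bromomethyl)benzene
Conditions: PBr3, CH2Cl2, 0 °C; crude bromide used at once
Reagents that add atoms: phosphorus tribromide BrP(Br)Br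
Why: Conversion of a primary benzylic alcohol into the bromide through its bromophosphite (SN2); the electron-rich benzylic bromide is not stored.

Step 4
Reactants: 5 bis(4,4,5,5-tetramethyl-1,3,2-dioxaborolan-2-yl)methane
Product: 6 [bis(4,4,5,5-tetramethyl-1,3,2-dioxaborolan-2-yl)methyl]lithium
Conditions: lithium 2,2,6,6-tetramethylpiperidide (1.0 equiv), THF, 0 °C; pentane added, solid filtered and dried under argon; one batch, stored at −20 °C under argon for steps 5 and 10
Reagents that add atoms: lithium 2,2,6,6-tetramethylpiperidide CC1(C)CCCC(C)(C)N1[Li]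
Why: Deprotonation of the methylene flanked by two boryl groups by a hindered, non-nucleophilic amide (formation of an α-boryl carbanion); the anion is stabilised by both empty boron p orbitals, so the lithium salt should be isolable as a moisture-sensitive solid.

Step 5
Reactants: 4 1,5-bis(benzyloxy)-3-bromo-2-(bromomethyl)benzene; 6 [bis(4,4,5,5-tetramethyl-1,3,2-dioxaborolan-2-yl)methyl]lithium
Product: 7 2,2'-{2-[2,4-bis(benzyloxy)-6-bromophenyl]ethane-1,1-diyl}bis(4,4,5,5-tetramethyl-1,3,2-dioxaborolane)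
Conditions: 6 (1.3 equiv), THF, 0 °C; 4 in THF added slowly, 0 → 22 °C
Reagents that add atoms: none
Why: SN2 alkylation of the lithiated geminal diboronate by the benzylic bromide; the stabilised carbanion does not exchange with the aryl bromide, and the excess of 6 over the slowly added 4 suppresses double alkylation.

Step 6
Reactants: 7 2,2'-{2-[2,4-bis(benzyloxy)-6-bromophenyl]ethane-1,1-diyl}bis(4,4,5,5-tetramethyl-1,3,2-dioxaborolane); 8 3,4-bis(benzyloxy)benzaldehyde
Product: 11 (2R,3R)-5,7-bis(benzyloxy)-2-[3,4-bis(benzyloxy)phenyl]-3,4-dihydro-2H-chromen-3-ol, via syn-hydroxyboronate 9 (not isolated), via 3-borylflavan 10 (not isolated)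
Conditions: (a) [Cu(NCMe)4]PF6 (10 mol %), BINOL-derived phosphoramidite L* (20 mol %, antipode giving Si-face attack), LiOtBu (1.2 equiv), 8 (1.2 equiv, 7 limiting), THF, 22 °C; (b) same flask, Pd(OAc)2 (5 mol %), 2-(di-tert-butylphosphino)-1,1'-binaphthyl (10 mol %), toluene, 65 °C; (c) H2O2, aq NaOH, 0 → 22 °C
Reagents that add atoms: hydrogen peroxide OO
Why: Proposed new method: LiOtBu and monovalent copper turn one boryl group of 7 into a chiral α-boryl alkylcopper (C3 nucleophile) that adds 1,2 to the Si face of 8 in a ligand-controlled transition state to give the syn lithium β-boryl alkoxide 9; zerovalent palladium then inserts into the C8a–Br bond of the same molecule, takes up the alkoxide O1 and closes the six-membered ring F by C(aryl)–O reductive elimination from a seven-membered palladacycle (formally a 6-exo etherification at C8a), so the aldehyde C2=O1 has added across C3 and C8a, and oxidative work-up replaces boron by hydroxyl. The closest known reaction types are the copper–phosphoramidite-catalysed enantio- and syn-selective 1,2-addition of 1,1-diborylalkanes to aryl aldehydes and the Buchwald–Hartwig intramolecular etherification of aryl bromides by secondary alcohols; new is their relay on one lithium alkoxide that carries a β-boryl group. C2 and C3 are both set by the chiral copper catalyst (syn adduct, hence 2,3-cis after closure; absolute sense from the ligand antipode), and C3 keeps its configuration because C–B oxidation is stereoretentive. The step needs syn over anti and Si over Re selectivity, which the catalyst supplies, and closure through O1 only, which is secured because C3 carries boron and not a hydroxyl, so a five-membered closure is impossible. Keeping 7 as the limiting partner leaves no geminal diboronate for palladium to cross-couple, and the lithium counter-ion and moderate temperature are chosen to disfavour syn-elimination of the β-oxidoboronate.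

Step 7
Reactants: 12 2-bromo-4-hydroxybenzaldehyde
Product: 13 4-(benzyloxy)-2-bromobenzaldehyde
Conditions: BnBr, K2CO3, DMF, 22 °C
Reagents that add atoms: benzyl bromide BrCc1ccccc1
Why: Williamson etherification of the phenol.

Step 8
Reactants: 13 4-(benzyloxy)-2-bromobenzaldehyde
Product: 14 [4-(benzyloxy)-2-bromophenyl]methanol
Conditions: NaBH4, THF/MeOH, 0 °C
Reagents that add atoms: none
Why: Borohydride reduction of the aryl aldehyde.

Step 9
Reactants: 14 [4-(benzyloxy)-2-bromophenyl]methanol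
Product: 15 4-(benzyloxy)-2-bromo-1-(bromomethyl)benzene
Conditions: PBr3, CH2Cl2, 0 °C; crude bromide used at once
Reagents that add atoms: phosphorus tribromide BrP(Br)Br
Why: Alcohol-to-bromide conversion through the bromophosphite (SN2).

Step 10
Reactants: 15 4-(benzyloxy)-2-bromo-1-(bromomethyl)benzene; 6 [bis(4,4,5,5-tetramethyl-1,3,2-dioxaborolan-2-yl)methyl]lithium
Product: 16 2,2'-{2-[4-(benzyloxy)-2-bromophenyl]ethane-1,1-diyl}bis(4,4,5,5-tetramethyl-1,3,2-dioxaborolane)
Conditions: 6 (1.3 equiv, from the batch of step 4), THF, 0 °C; 15 in THF added slowly, 0 → 22 °C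
Reagents that add atoms: none
Why: SN2 alkylation of the lithiated geminal diboronate by the benzylic bromide, as in step 5.

Step 11
Reactants: 16 2,2'-{2-[4-(benzyloxy)-2-bromophenyl]ethane-1,1-diyl}bis(4,4,5,5-tetramethyl-1,3,2-dioxaborolane); 17 4-(benzyloxy)benzaldehyde
Product: 20 (2R,3R)-7-(benzyloxy)-2-[4-(benzyloxy)phenyl]-3,4-dihydro-2H-chromen-3-ol, via syn-hydroxyboronate 18 (not isolated), via 3-borylflavan 19 (not isolated)
Conditions: (a) [Cu(NCMe)4]PF6 (10 mol %), phosphoramidite L* (20 mol %), LiOtBu (1.2 equiv), 17 (1.2 equiv), THF, 22 °C; (b) same flask, Pd(OAc)2 (5 mol %), 2-(di-tert-butylphosphino)-1,1'-binaphthyl (10 mol %), toluene, 65 °C; (c) H2O2, aq NaOH, 0 → 22 °C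
Reagents that add atoms: hydrogen peroxide OO
Why: Proposed new method: as in step 6, the copper-bound α-boryl alkyl group from 16 adds syn-selectively to the Si face of 17, zerovalent palladium closes ring C by C(aryl)–O reductive elimination on the lithium alkoxide 18, and stereoretentive C–B oxidation of 19 gives the 2,3-cis (2R,3R) flavan-3-ol under catalyst control; the closest known reaction types are the copper-catalysed addition of 1,1-diborylalkanes to aryl aldehydes and the Buchwald–Hartwig intramolecular etherification.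

Step 12
Reactants: 20 (2R,3R)-7-(benzyloxy)-2-[4-(benzyloxy)phenyl]-3,4-dihydro-2H-chromen-3-ol
Product: 21 (2R,3R,4S)-7-(benzyloxy)-2-[4-(benzyloxy)phenyl]-4-(2-ethoxyethoxy)-3,4-dihydro-2H-chromen-3-ol
Conditions: DDQ (2 equiv), 2-ethoxyethanol (excess), CH2Cl2, 22 °C, dark
Reagents that add atoms: 2-ethoxyethanol CCOCCO
Why: DDQ should abstract hydride from C4, the benzylic position activated by O1 (ortho) and the 7-benzyloxy group (para), and the cation is captured by the alcohol anti to the 2-aryl and 3-hydroxyl groups (4β), an oxidative benzylic etherification of the type used to activate C4 of flavan-3-ol benzyl ethers.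

Step 13
Reactants: 21 (2R,3R,4S)-7-(benzyloxy)-2-[4-(benzyloxy)phenyl]-4-(2-ethoxyethoxy)-3,4-dihydro-2H-chromen-3-ol; 11 (2R,3R)-5,7-bis(benzyloxy)-2-[3,4-bis(benzyloxy)phenyl]-3,4-dihydro-2H-chromen-3-ol
Product: 22 (2R,3R)-5,7-bis(benzyloxy)-8-{(2R,3R,4R)-7-(benzyloxy)-2-[4-(benzyloxy)phenyl]-3-hydroxy-3,4-dihydro-2H-chromen-4-yl}-2-[3,4-bis(benzyloxy)phenyl]-3,4-dihydro-2H-chromen-3-ol
Conditions: TMSOTf (0.2 equiv), 11 (3 equiv), CH2Cl2, −78 → −30 °C
Reagents that add atoms: none
Why: TMSOTf ionises the C4 ether of 21 to the flavan-4-yl cation (stabilised by O1 and the 7-benzyloxy group), which is trapped in a Friedel–Crafts alkylation by C8 of 11 (the more accessible of its two nucleophilic ring positions) on the β face, anti to the α-oriented 2-aryl and 3-hydroxyl groups, so that C4 becomes 4R (3,4-trans).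

Step 14
Reactants: 22 the hexa-O-benzyl dimer of step 13
Product: 23 (2R,3R)-2-(3,4-dihydroxyphenyl)-8-[(2R,3R,4R)-3,7-dihydroxy-2-(4-hydroxyphenyl)-3,4-dihydro-2H-chromen-4-yl]-3,4-dihydro-2H-chromene-3,5,7-triol
Conditions: H2 (1 atm), Pd(OH)2 on carbon, THF/MeOH/H2O, 22 °C
Reagents that add atoms: none
Why: Hydrogenolysis of the six benzyl ethers under neutral conditions should leave the benzylic C2–O1 bonds and the interflavan C4–C8 bond intact and give the free dimer.

**Compound list**

1 | 1,3-bis(benzyloxy)-5-bromobenzene | Brc1cc(OCc2ccccc2)cc(OCc2ccccc2)c1 | starting material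
2 | 2,4-bis(benzyloxy)-6-bromobenzaldehyde | O=Cc1c(Br)cc(OCc2ccccc2)cc1OCc1ccccc1 | intermediate
3 | [2,4-bis(benzyloxy)-6-bromophenyl]methanol | OCc1c(Br)cc(OCc2ccccc2)cc1OCc1ccccc1 | intermediate
4 | 1,5-bis(benzyloxy)-3-bromo-2-(bromomethyl)benzene | BrCc1c(Br)cc(OCc2ccccc2)cc1OCc1ccccc1 | intermediate
5 | bis(4,4,5,5-tetramethyl-1,3,2-dioxaborolan-2-yl)methane | CC1(C)OB(CB2OC(C)(C)C(C)(C)O2)OC1(C)C | starting material
6 | [bis(4,4,5,5-tetramethyl-1,3,2-dioxaborolan-2-yl)methyl]lithium (isolated solid, kept under argon) | [Li]C(B1OC(C)(C)C(C)(C)O1)B1OC(C)(C)C(C)(C)O1 | intermediate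
7 | 2,2'-{2-[2,4-bis(benzyloxy)-6-bromophenyl]ethane-1,1-diyl}bis(4,4,5,5-tetramethyl-1,3,2-dioxaborolane) | CC1(C)OB(C(Cc2c(Br)cc(OCc3ccccc3)cc2OCc2ccccc2)B2OC(C)(C)C(C)(C)O2)OC1(C)C | intermediate
8 | 3,4-bis(benzyloxy)benzaldehyde | O=Cc1ccc(OCc2ccccc2)c(OCc2ccccc2)c1 | starting material
9 | (1S,2R)-1-[3,4-bis(benzyloxy)phenyl]-3-[2,4-bis(benzyloxy)-6-bromophenyl]-2-(4,4,5,5-tetramethyl-1,3,2-dioxaborolan-2-yl)propan-1-ol (syn; formed as its lithium alkoxide, not isolated) | O[C@H](c1ccc(OCc2ccccc2)c(OCc2ccccc2)c1)[C@@H](Cc1c(Br)cc(OCc2ccccc2)cc1OCc1ccccc1)B1OC(C)(C)C(C)(C)O1 | intermediate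
10 | 2-{(2S,3R)-5,7-bis(benzyloxy)-2-[3,4-bis(benzyloxy)phenyl]-3,4-dihydro-2H-chromen-3-yl}-4,4,5,5-tetramethyl-1,3,2-dioxaborolane (2,3-cis; not isolated) | CC1(C)OB([C@@H]2Cc3c(OCc4ccccc4)cc(OCc4ccccc4)cc3O[C@@H]2c2ccc(OCc3ccccc3)c(OCc3ccccc3)c2)OC1(C)C | intermediate
11 | (2R,3R)-5,7-bis(benzyloxy)-2-[3,4-bis(benzyloxy)phenyl]-3,4-dihydro-2H-chromen-3-ol (2,3-cis; tetra-O-benzyl epicatechin) | O[C@@H]1Cc2c(OCc3ccccc3)cc(OCc3ccccc3)cc2O[C@@H]1c1ccc(OCc2ccccc2)c(OCc2ccccc2)c1 | intermediate
12 | 2-bromo-4-hydroxybenzaldehyde | O=Cc1ccc(O)cc1Br | starting material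
13 | 4-(benzyloxy)-2-bromobenzaldehyde | O=Cc1ccc(OCc2ccccc2)cc1Br | intermediate
14 | [4-(benzyloxy)-2-bromophenyl]methanol | OCc1ccc(OCc2ccccc2)cc1Br | intermediate
15 | 4-(benzyloxy)-2-bromo-1-(bromomethyl)benzene | BrCc1ccc(OCc2ccccc2)cc1Br | intermediate
16 | 2,2'-{2-[4-(benzyloxy)-2-bromophenyl]ethane-1,1-diyl}bis(4,4,5,5-tetramethyl-1,3,2-dioxaborolane) | CC1(C)OB(C(Cc2ccc(OCc3ccccc3)cc2Br)B2OC(C)(C)C(C)(C)O2)OC1(C)C | intermediate
17 | 4-(benzyloxy)benzaldehyde | O=Cc1ccc(OCc2ccccc2)cc1 | starting material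
18 | (1S,2R)-1-[4-(benzyloxy)phenyl]-3-[4-(benzyloxy)-2-bromophenyl]-2-(4,4,5,5-tetramethyl-1,3,2-dioxaborolan-2-yl)propan-1-ol (syn; formed as its lithium alkoxide, not isolated) | O[C@H](c1ccc(OCc2ccccc2)cc1)[C@@H](Cc1ccc(OCc2ccccc2)cc1Br)B1OC(C)(C)C(C)(C)O1 | intermediate
19 | 2-{(2S,3R)-7-(benzyloxy)-2-[4-(benzyloxy)phenyl]-3,4-dihydro-2H-chromen-3-yl}-4,4,5,5-tetramethyl-1,3,2-dioxaborolane (2,3-cis; not isolated) | CC1(C)OB([C@@H]2Cc3ccc(OCc4ccccc4)cc3O[C@@H]2c2ccc(OCc3ccccc3)cc2)OC1(C)C | intermediate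
20 | (2R,3R)-7-(benzyloxy)-2-[4-(benzyloxy)phenyl]-3,4-dihydro-2H-chromen-3-ol (2,3-cis; di-O-benzyl epiguibourtinidol) | O[C@@H]1Cc2ccc(OCc3ccccc3)cc2O[C@@H]1c1ccc(OCc2ccccc2)cc1 | intermediate
21 | (2R,3R,4S)-7-(benzyloxy)-2-[4-(benzyloxy)phenyl]-4-(2-ethoxyethoxy)-3,4-dihydro-2H-chromen-3-ol (2,3-cis, 4β) | c1ccccc1COc1ccc([C@H]2Oc3cc(OCc4ccccc4)ccc3[C@H](OCCOCC)[C@H]2O)cc1 | intermediate
22 | (2R,3R)-5,7-bis(benzyloxy)-8-{(2R,3R,4R)-7-(benzyloxy)-2-[4-(benzyloxy)phenyl]-3-hydroxy-3,4-dihydro-2H-chromen-4-yl}-2-[3,4-bis(benzyloxy)phenyl]-3,4-dihydro-2H-chromen-3-ol | c1ccccc1COc1ccc([C@H]2Oc3cc(OCc4ccccc4)ccc3[C@H](c3c(OCc4ccccc4)cc(OCc4ccccc4)c4c3O[C@H](c3ccc(OCc5ccccc5)c(OCc5ccccc5)c3)[C@H](O)C4)[C@H]2O)cc1 | intermediate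
23 | (2R,3R)-2-(3,4-dihydroxyphenyl)-8-[(2R,3R,4R)-3,7-dihydroxy-2-(4-hydroxyphenyl)-3,4-dihydro-2H-chromen-4-yl]-3,4-dihydro-2H-chromene-3,5,7-triol | Oc1ccc([C@H]2Oc3cc(O)ccc3[C@H](c3c(O)cc(O)c4c3O[C@H](c3ccc(O)c(O)c3)[C@H](O)C4)[C@H]2O)cc1 | target

**Count and risks**

Total step count: 14. Longest linear sequence: 8 steps (12 → 23 through steps 7–14).

Steps most likely to fail:

1. Step 6. When the flask is warmed for the etherification, the lithium β-oxidoboronate may undergo syn-elimination (boron-Wittig pathway) to a 1,3-diarylpropene; the palladium alkoxide may lose β-hydride; and the bulky geminal diboronate may erode syn selectivity. Fallback, setting out from 7 and 8 and returning at 11: the copper-catalysed addition is run alone and quenched cold, and the hydroxyboronate 9 is isolated. Its boron is made tetracoordinate with KHF2 in MeOH/H2O to give potassium {(1S,2R)-1-[3,4-bis(benzyloxy)phenyl]-3-[2,4-bis(benzyloxy)-6-bromophenyl]-1-hydroxypropan-2-yl}trifluoroborate F1, which has no empty orbital for the elimination. F1 is closed by an Ullmann etherification (CuI, 1,10-phenanthroline, Cs2CO3, DMF, 90 °C) to potassium {(2S,3R)-5,7-bis(benzyloxy)-2-[3,4-bis(benzyloxy)phenyl]-3,4-dihydro-2H-chromen-3-yl}trifluoroborate F2. F2 is oxidised with retention by KHSO5 (as 2KHSO5·KHSO4·K2SO4) in acetone/water to 11.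

2. Step 11. The same processes threaten this step: elimination of the β-oxidoboronate on warming and β-hydride loss at palladium. Fallback, setting out from 16 and 17 and returning at 20: the copper-catalysed addition is run alone and 18 is isolated. KHF2 converts it into potassium {(1S,2R)-1-[4-(benzyloxy)phenyl]-3-[4-(benzyloxy)-2-bromophenyl]-1-hydroxypropan-2-yl}trifluoroborate F3. Ullmann etherification (CuI, 1,10-phenanthroline, Cs2CO3, DMF, 90 °C) gives potassium {(2S,3R)-7-(benzyloxy)-2-[4-(benzyloxy)phenyl]-3,4-dihydro-2H-chromen-3-yl}trifluoroborate F4. Oxidation with KHSO5 in acetone/water gives 20.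

3. Step 13. The 5-deoxy C4 ether may ionise incompletely at low temperature; at higher temperature attack at C6 may compete with attack at C8, and acid may open ring C at C2 with epimerisation. Fallback, setting out from 21 and returning at 22: 21 is treated with benzyl mercaptan and BF3·OEt2 at −20 °C to give (2R,3S,4S)-7-(benzyloxy)-2-[4-(benzyloxy)phenyl]-4-(benzylsulfanyl)-3,4-dihydro-2H-chromen-3-ol F5. F5 is activated under mild thiophilic conditions with AgBF4 in THF at 0 °C in the presence of 11 (3 equiv) to give 22.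

Further compounds

F1 | step 6 | potassium {(1S,2R)-1-[3,4-bis(benzyloxy)phenyl]-3-[2,4-bis(benzyloxy)-6-bromophenyl]-1-hydroxypropan-2-yl}trifluoroborate | [K+].O[C@H](c1ccc(OCc2ccccc2)c(OCc2ccccc2)c1)[C@@H](Cc1c(Br)cc(OCc2ccccc2)cc1OCc1ccccc1)[B-](F)(F)F
F2 | step 6 | potassium {(2S,3R)-5,7-bis(benzyloxy)-2-[3,4-bis(benzyloxy)phenyl]-3,4-dihydro-2H-chromen-3-yl}trifluoroborate | [K+].F[B-](F)(F)[C@@H]1Cc2c(OCc3ccccc3)cc(OCc3ccccc3)cc2O[C@@H]1c1ccc(OCc2ccccc2)c(OCc2ccccc2)c1
F3 | step 11 | potassium {(1S,2R)-1-[4-(benzyloxy)phenyl]-3-[4-(benzyloxy)-2-bromophenyl]-1-hydroxypropan-2-yl}trifluoroborate | [K+].O[C@H](c1ccc(OCc2ccccc2)cc1)[C@@H](Cc1ccc(OCc2ccccc2)cc1Br)[B-](F)(F)F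
F4 | step 11 | potassium {(2S,3R)-7-(benzyloxy)-2-[4-(benzyloxy)phenyl]-3,4-dihydro-2H-chromen-3-yl}trifluoroborate | [K+].F[B-](F)(F)[C@@H]1Cc2ccc(OCc3ccccc3)cc2O[C@@H]1c1ccc(OCc2ccccc2)cc1
F5 | step 13 | (2R,3S,4S)-7-(benzyloxy)-2-[4-(benzyloxy)phenyl]-4-(benzylsulfanyl)-3,4-dihydro-2H-chromen-3-ol | c1ccccc1COc1ccc([C@H]2Oc3cc(OCc4ccccc4)ccc3[C@H](SCc3ccccc3)[C@H]2O)cc1
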